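**Plan**
1. Retrosynthesis: C4'–H is traced back to a helper C4'–OH (tetronic acid). The furanone bond C3'–C2' is then cut (C3' = ring carbon on C8 of ring A, C2' = lactone carbonyl; furanone numbered O1', C2', C3', C4', C5'Me2). The carbonate carbon C2' goes back to CO2, C8–C3' to an aryl iodide plus 2-methylbut-3-yn-2-ol, and C8–I and O–CH3 to 7-hydroxyflavone.
2. Forward: the flavone (rings A, B and C) is bought intact, iodinated at C8 and O-methylated. Sonogashira coupling attaches the C3'–C4'–C5'Me2–O1' chain, and CO2 is clipped on as a temporary 1,3-dioxolan-2-one ring.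
3. Base then moves the carboxyl carbon from the enol oxygen to C3', which closes the furanone. The helper C4'–OH is removed through its triflate.
4. Enabling feature: O1' sits on the quaternary carbon C5' and C2' has the oxidation level of CO2. A C4' ketone can therefore enolize only toward C3' (benzylic to C8 of ring A), and an O1'-bound carbonate can acylate C3'.
5. Stereochemistry: the target has no stereocentre. The only stereo-element on the way, the Z alkene of the cyclic carbonate (anti oxy-argentation), is erased in the key step.

Key step: step 5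

Remark on the chemistry: the C8–C3' axis is taken as freely rotating, and 7-hydroxyflavone and 2-methylbut-3-yn-2-ol are taken as commercial.

**Route**

Step 1
Reactants: 1 7-hydroxyflavone (7-hydroxy-2-phenyl-4H-chromen-4-one)
Product: 2 7-hydroxy-8-iodoflavone
Conditions: NIS (1.0 equiv), DMF, 0 °C to rt
Reagents that add atoms: N-iodosuccinimide, O=C1CCC(=O)N1I
Why: Electrophilic aromatic iodination of a phenol should occur at C8 of ring A, which lies between the 7-hydroxyl and the pyranone oxygen and is the most nucleophilic position of 7-hydroxychromones, and one equivalent of NIS should stop at the monoiodide.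

Step 2
Reactants: 2 7-hydroxy-8-iodoflavone
Product: 3 8-iodo-7-methoxyflavone
Conditions: MeI, K2CO3, acetone, reflux
Reagents that add atoms: iodomethane, CI
Why: Williamson ether synthesis, in which the acidic 7-phenol (a vinylogous acid through the pyranone carbonyl) is deprotonated by K2CO3 and should be methylated on oxygen despite the ortho iodine.

Step 3
Reactants: 3 8-iodo-7-methoxyflavone; 4 2-methylbut-3-yn-2-ol
Product: 5 8-(3-hydroxy-3-methylbut-1-yn-1-yl)-7-methoxy-2-phenyl-4H-chromen-4-one
Conditions: PdCl2(PPh3)2 (5 mol %), CuI (10 mol %), Et3N, DMF, 70 °C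
Reagents that add atoms: none
Why: Sonogashira coupling, in which zerovalent palladium should insert into the aryl C–I bond even of this di-ortho-substituted iodide, and the small linear copper acetylide of 4 couples with the free tertiary alcohol tolerated.

Step 4
Reactants: 5 8-(3-hydroxy-3-methylbut-1-yn-1-yl)-7-methoxy-2-phenyl-4H-chromen-4-one
Product: 6 (Z)-5-[(7-methoxy-4-oxo-2-phenyl-4H-chromen-8-yl)methylidene]-4,4-dimethyl-1,3-dioxolan-2-one
Conditions: AgOAc (10 mol %), DBU (1.0 equiv), CO2 (1.0 MPa), toluene/CH2Cl2, 25 °C
Reagents that add atoms: carbon dioxide, O=C=O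
Why: AgOAc-catalysed carboxylative cyclization of a propargylic alcohol, in which DBU and CO2 turn the tertiary alcohol into a carbonate anion whose oxygen should add anti to the silver-activated alkyne in a 5-exo-dig closure, and protodeargentation then gives the Z-alkylidene cyclic carbonate.

Step 5
Reactants: 6 (Z)-5-[(7-methoxy-4-oxo-2-phenyl-4H-chromen-8-yl)methylidene]-4,4-dimethyl-1,3-dioxolan-2-one
Product: 9 4-hydroxy-3-(7-methoxy-4-oxo-2-phenyl-4H-chromen-8-yl)-5,5-dimethylfuran-2(5H)-one, via potassium enolate tert-butyl carbonate 7 (not isolated), via potassium tetronate 8 (not isolated)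
Conditions: KOtBu (1.5 equiv), THF (0.02 M), 0 °C to 40 °C; then 1 M HCl
Reagents that add atoms: none
Why: Proposed new method: tert-butoxide should add to the carbonate carbonyl of 6 and expel the enolate oxygen, which unmasks potassium enolate 7 with the former CO2 carbon still held on the tertiary oxygen O1' as a tert-butyl carbonate; the enolate carbon C3' then attacks this carbonate carbonyl, tert-butoxide leaves, and the 3-aryl-furan-2,4-dione is deprotonated at once to tetronate 8, so the net change is a base-mediated 1,3-shift of the carboxyl carbon from oxygen to carbon. The closest known reaction types are the base-mediated rearrangement of 5-alkylidene-oxazolidin-2-ones (made from propargylic amines and CO2) to tetramic acids by ring opening and C-acylation, the alkoxide-induced opening of alkylidene cyclic carbonates to 2-oxoalkyl carbonates, and the Claisen cyclization of 4-oxo esters to cyclopentane-1,3-diones. The furanone ring closes in the 5-(enolendo)-exo-trig mode, which is geometrically demanding, hence the warming and the high dilution that keeps the carboxyl transfer intramolecular. No stereocentre is formed, and the Z geometry of 7 is lost in the planar tetronate. The step needs C- over O-acylation: O-acylation only returns 6 and is reversible under tert-butoxide, whereas C-acylation is made irreversible by deprotonation to the vinylogous carboxylate 8. Only one enolate can form because the ketone carbon C4' is flanked by the quaternary carbon C5', whose gem-dimethyl group also holds the carbonate over C3', and the flavone carries no competing acidic C–H.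

Step 6
Reactants: 9 4-hydroxy-3-(7-methoxy-4-oxo-2-phenyl-4H-chromen-8-yl)-5,5-dimethylfuran-2(5H)-one
Product: 10 4-(7-methoxy-4-oxo-2-phenyl-4H-chromen-8-yl)-2,2-dimethyl-5-oxo-2,5-dihydrofuran-3-yl trifluoromethanesulfonate
Conditions: Tf2O (1.1 equiv), iPr2NEt, CH2Cl2, −78 °C
Reagents that add atoms: trifluoromethanesulfonic anhydride, O=S(=O)(OS(=O)(=O)C(F)(F)F)C(F)(F)F
Why: O-sulfonylation of the ammonium tetronate should occur at the C4' oxygen, the site at which 3-aryl-5,5-disubstituted tetronic acids are acylated, and at −78 °C the tetronate is far more nucleophilic than the flavone carbonyl.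

Step 7
Reactants: 10 4-(7-methoxy-4-oxo-2-phenyl-4H-chromen-8-yl)-2,2-dimethyl-5-oxo-2,5-dihydrofuran-3-yl trifluoromethanesulfonate
Product: 11 8-(5,5-dimethyl-2-oxo-2,5-dihydrofuran-3-yl)-7-methoxy-2-phenyl-4H-chromen-4-one
Conditions: Pd(OAc)2 (5 mol %), PPh3 (10 mol %), HCO2H, Bu3N, DMF, 60 °C
Reagents that add atoms: none
Why: Palladium-catalysed formate reduction of an enol triflate, in which zerovalent palladium should insert into the electron-poor C4'–OTf bond, formate replaces triflate and loses CO2 to give a palladium hydride, and reductive elimination installs C4'–H without touching the flavone or the lactone.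

**Compound list**
1 | 7-hydroxyflavone (7-hydroxy-2-phenyl-4H-chromen-4-one) | Oc1ccc2c(=O)cc(-c3ccccc3)oc2c1 | starting material
2 | 7-hydroxy-8-iodoflavone | Oc1ccc2c(=O)cc(-c3ccccc3)oc2c1I | intermediate
3 | 8-iodo-7-methoxyflavone | COc1ccc2c(=O)cc(-c3ccccc3)oc2c1I | intermediate
4 | 2-methylbut-3-yn-2-ol | CC(C)(O)C#C | starting material
5 | 8-(3-hydroxy-3-methylbut-1-yn-1-yl)-7-methoxy-2-phenyl-4H-chromen-4-one | COc1ccc2c(=O)cc(-c3ccccc3)oc2c1C#CC(C)(C)O | intermediate
6 | (Z)-5-[(7-methoxy-4-oxo-2-phenyl-4H-chromen-8-yl)methylidene]-4,4-dimethyl-1,3-dioxolan-2-one | COc1ccc2c(=O)cc(-c3ccccc3)oc2c1/C=C1\OC(=O)OC1(C)C | intermediate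
7 | potassium enolate tert-butyl carbonate: potassium (Z)-3-[(tert-butoxycarbonyl)oxy]-1-(7-methoxy-4-oxo-2-phenyl-4H-chromen-8-yl)-3-methylbut-1-en-2-olate (not isolated) | COc1ccc2c(=O)cc(-c3ccccc3)oc2c1/C=C(\[O-])C(C)(C)OC(=O)OC(C)(C)C.[K+] | intermediate
8 | potassium tetronate: potassium 4-(7-methoxy-4-oxo-2-phenyl-4H-chromen-8-yl)-2,2-dimethyl-5-oxo-2,5-dihydrofuran-3-olate (not isolated) | COc1ccc2c(=O)cc(-c3ccccc3)oc2c1C1=C([O-])C(C)(C)OC1=O.[K+] | intermediate
9 | 4-hydroxy-3-(7-methoxy-4-oxo-2-phenyl-4H-chromen-8-yl)-5,5-dimethylfuran-2(5H)-one | COc1ccc2c(=O)cc(-c3ccccc3)oc2c1C1=C(O)C(C)(C)OC1=O | intermediate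
10 | 4-(7-methoxy-4-oxo-2-phenyl-4H-chromen-8-yl)-2,2-dimethyl-5-oxo-2,5-dihydrofuran-3-yl trifluoromethanesulfonate | COc1ccc2c(=O)cc(-c3ccccc3)oc2c1C1=C(OS(=O)(=O)C(F)(F)F)C(C)(C)OC1=O | intermediate
11 | 8-(5,5-dimethyl-2-oxo-2,5-dihydrofuran-3-yl)-7-methoxy-2-phenyl-4H-chromen-4-one | COc1ccc2c(=O)cc(-c3ccccc3)oc2c1C1=CC(C)(C)OC1=O | target

**Count and risks**
Total step count: 7. Longest linear sequence: 7 steps (1 to 11).

Steps most likely to fail:

1. Step 5 (bears the label "Proposed new method:"). The tethered enolate may re-close on oxygen faster than on carbon, pass the carboxyl group on intermolecularly, or lose it altogether, because the enolendo C-acylation is slow. Alkoxide may also attack C2 of the pyranone ring. The fallback uses known chemistry: it sets out from alkynol 5 and comes back to the route at target 11. Compound 5 is heated with Pd(dba)2, 1,4-bis(diphenylphosphino)butane and CO/H2 in CH2Cl2 at 95 °C. This palladium-catalysed cyclocarbonylation of an alkynol to a furan-2(5H)-one should place the CO carbon on the aryl-bearing alkyne carbon and close the lactone onto the gem-dimethyl carbon. No new compound arises on this path (F0), and steps 4 to 7 are then not needed.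

2. Step 7. Nucleophilic cleavage of the vinylogous acyl triflate by formate or amine (return to the tetronic acid) may outrun oxidative addition at the crowded C4' position. The fallback sets out from tetronic acid 9 and comes back at target 11. Compound 9 is treated with oxalyl bromide and catalytic DMF in CH2Cl2 to give 4-bromo-3-(7-methoxy-4-oxo-2-phenyl-4H-chromen-8-yl)-5,5-dimethylfuran-2(5H)-one F1. This vinyl bromide does not hydrolyse under the reduction conditions and should be reduced in a radical chain with Bu3SnH and AIBN in benzene at 80 °C to 11.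

3. Step 4. The carboxylative cyclization may be slow on the di-ortho-substituted, electron-rich aryl alkyne, and 6-endo closure or Meyer–Schuster rearrangement of the propargylic alcohol may compete. The fallback sets out from alkynol 5 and comes back at cyclic carbonate 6. Compound 5 is acylated with di-tert-butyl dicarbonate and catalytic DMAP in MeCN to give tert-butyl 4-(7-methoxy-4-oxo-2-phenyl-4H-chromen-8-yl)-2-methylbut-3-yn-2-yl carbonate F2. With catalytic (Ph3P)AuNTf2 in CH2Cl2 at rt the carbonyl oxygen of F2 should add anti to the gold-activated alkyne, and loss of the tert-butyl group as 2-methylpropene then gives 6.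

**Further compounds**
F0 | step 5 | none | none
F1 | step 7 | 4-bromo-3-(7-methoxy-4-oxo-2-phenyl-4H-chromen-8-yl)-5,5-dimethylfuran-2(5H)-one | COc1ccc2c(=O)cc(-c3ccccc3)oc2c1C1=C(Br)C(C)(C)OC1=O
F2 | step 4 | tert-butyl 4-(7-methoxy-4-oxo-2-phenyl-4H-chromen-8-yl)-2-methylbut-3-yn-2-yl carbonate | COc1ccc2c(=O)cc(-c3ccccc3)oc2c1C#CC(C)(C)OC(=O)OC(C)(C)C
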